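**Plan**

1. Numbering used here: isochromene skeleton C1, O2, C3, C4, C4a, C5, C6, C7, C8, C8a; ring A is the pyran, ring B the carbocycle.
2. Retrosynthesis: the ring-fusion bond C4a–C8a and the bond C5–C6 are cut in one retro-step, which opens both rings to an acyclic (Z)-α-bromo-β-alkoxy enone aldehyde. Then O2–C1 (oxa-Michael), C8–C8a (acetylide on a Weinreb amide), the stearate C–O bond and C6–C7 (enolate hydroxymethylation) are cut.
3. Enabling feature: the cross-conjugated diene C1=C8a–C4a=C5 that runs through both rings. C8a is the α-carbon of a vinylogous ester and can carry bromide, C4a=C5–H is the imprint of a terminal alkyne on the O2–C3–C4 tether, and the C6 ketone beside C5–H is the imprint of an aldehyde C–H.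
4. Forward: a linear chain is grown from (S)-lactic acid (C7, its methyl, C8), formaldehyde (C6), ethynylmagnesium bromide (C8a, C1) and (R)-pent-4-yn-2-ol (O2, C3, C4, C4a, C5). The last step closes ring A by carbopalladation and ring B by acylative capture and gives the target directly.
5. Stereochemistry: C7 comes from (S)-lactic acid by self-regeneration of the stereocentre through a tert-butyl dioxolanone (electrophile anti to tert-butyl) and is quaternary and non-enolisable from then on. C3 is bought with (R)-pent-4-yn-2-ol and its C–O bond is never broken.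
6. Helpers: the pivalaldehyde acetal, the triethylsilyl ether (masked C6 aldehyde) and the C8a bromide; all are gone by the end of step 9.

Key step: step 9

Remark: (R)-pent-4-yn-2-ol and octadecanoyl chloride are taken as commercial compounds; the tertiary stearate is installed early so that no protecting-group step follows the key step.

**Route**

Step 1
Reactants: 1 (S)-lactic acid; 2 pivalaldehyde
Product: 3 (2S,5S)-2-tert-butyl-5-methyl-1,3-dioxolan-4-one
Conditions: p-TsOH·H2O (cat.), pentane, reflux, Dean–Stark trap; crystallisation from pentane/Et2O at −78 °C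
Reagents that add atoms: none
Why: Acid-catalysed acetalisation of the α-hydroxy acid (dioxolanone formation for self-regeneration of stereocentres) should give mainly the cis acetal, in which the lactate centre is unchanged and the new acetal centre (2S) is the temporary stereocentre, the cis isomer being purified by low-temperature crystallisation.

Step 2
Reactants: 3 (2S,5S)-2-tert-butyl-5-methyl-1,3-dioxolan-4-one
Product: 6 (2S,5R)-2-tert-butyl-5-methyl-5-{[(triethylsilyl)oxy]methyl}-1,3-dioxolan-4-one, via lithium enolate 4 (not isolated), via lithium alkoxide 5 (not isolated)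
Conditions: LiN(i-Pr)2 (LDA), THF, −78 °C; CH2O (gas, from cracked paraformaldehyde), −78 → −40 °C; Et3SiCl, −40 → 0 °C
Reagents that add atoms: formaldehyde, C=O; chlorotriethylsilane, CC[Si](CC)(CC)Cl
Why: Aldol addition of the dioxolanone lithium enolate to formaldehyde followed by O-silylation of the aldolate, in which the electrophile should enter anti to the tert-butyl group and so set the quaternary centre (the future C7) as 5R.

Step 3
Reactants: 6 (2S,5R)-2-tert-butyl-5-methyl-5-{[(triethylsilyl)oxy]methyl}-1,3-dioxolan-4-one
Product: 7 (2R)-2-hydroxy-N-methoxy-N,2-dimethyl-3-[(triethylsilyl)oxy]propanamide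
Conditions: MeNH(OMe)·HCl, i-PrMgCl, THF, −20 → 0 °C
Reagents that add atoms: N,O-dimethylhydroxylamine hydrochloride, CNOC.Cl
Why: Weinreb aminolysis of the activated (acylal-type) lactone by the chloromagnesium amide, after which the hemiacetal alkoxide collapses and releases pivalaldehyde, while the quaternary centre has no α-hydrogen and cannot epimerise.

Step 4
Reactants: 7 (2R)-2-hydroxy-N-methoxy-N,2-dimethyl-3-[(triethylsilyl)oxy]propanamide; 8 octadecanoyl chloride
Product: 9 (2R)-1-[methoxy(methyl)amino]-2-methyl-1-oxo-3-[(triethylsilyl)oxy]propan-2-yl octadecanoate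
Conditions: Et3N, DMAP, CH2Cl2, 0 °C → rt
Reagents that add atoms: none
Why: DMAP-catalysed acylation of the tertiary alcohol puts the final ester in place early, where it also blocks the α-ketol shift and the furanone formation that a free tertiary hydroxyl would allow in later steps.

Step 5
Reactants: 9 (2R)-1-[methoxy(methyl)amino]-2-methyl-1-oxo-3-[(triethylsilyl)oxy]propan-2-yl octadecanoate
Product: 10 (2R)-2-methyl-3-oxo-1-[(triethylsilyl)oxy]pent-4-yn-2-yl octadecanoate
Conditions: HC≡CMgBr, THF, −20 → 0 °C; inverse quench into cold 0.5 M aq. HCl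
Reagents that add atoms: ethynylmagnesium bromide, C#C[Mg]Br
Why: Weinreb ketone synthesis, in which the chelated tetrahedral intermediate stops at the ketone stage, the ester of a tertiary alcohol is much less reactive than the Weinreb amide, and the acidic inverse quench keeps the liberated hydroxylamine from adding to the ynone.

Step 6
Reactants: 10 (2R)-2-methyl-3-oxo-1-[(triethylsilyl)oxy]pent-4-yn-2-yl octadecanoate; 11 (R)-pent-4-yn-2-ol
Product: 12 (2R,4E)-2-methyl-3-oxo-5-{[(2R)-pent-4-yn-2-yl]oxy}-1-[(triethylsilyl)oxy]pent-4-en-2-yl octadecanoate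
Conditions: DABCO (10 mol %), CH2Cl2, 0 °C → rt
Reagents that add atoms: none
Why: Amine-catalysed oxa-Michael addition of the secondary alcohol to the terminal ynone should give the (E)-β-alkoxy enone (vinylogous ester), C3 entering with its oxygen and not being touched.

Step 7
Reactants: 12 (2R,4E)-2-methyl-3-oxo-5-{[(2R)-pent-4-yn-2-yl]oxy}-1-[(triethylsilyl)oxy]pent-4-en-2-yl octadecanoate
Product: 13 (2R,4Z)-4-bromo-2-methyl-3-oxo-5-{[(2R)-pent-4-yn-2-yl]oxy}-1-[(triethylsilyl)oxy]pent-4-en-2-yl octadecanoate
Conditions: NBS, CH2Cl2, 0 °C; then Et3N, 0 °C → rt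
Reagents that add atoms: N-bromosuccinimide, O=C1CCC(=O)N1Br
Why: Electrophilic bromination of the vinylogous ester at its nucleophilic α-carbon followed by loss of a proton (bromination–dehydrobromination) should give the α-bromo-β-alkoxy enone as the more stable (Z) isomer with oxygen trans to the acyl group, the terminal alkyne being far less nucleophilic than the enol ether.

Step 8
Reactants: 13 (2R,4Z)-4-bromo-2-methyl-3-oxo-5-{[(2R)-pent-4-yn-2-yl]oxy}-1-[(triethylsilyl)oxy]pent-4-en-2-yl octadecanoate
Product: 14 (2R,4Z)-4-bromo-2-methyl-1,3-dioxo-5-{[(2R)-pent-4-yn-2-yl]oxy}pent-4-en-2-yl octadecanoate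
Conditions: (COCl)2, DMSO, CH2Cl2, −78 → −30 °C; Et3N, −78 → 0 °C; cold pH 7 buffer work-up, used at once
Reagents that add atoms: none
Why: Swern oxidation applied directly to a primary triethylsilyl ether (oxidative desilylation) should give the aldehyde without passing through a free primary alcohol next to the tertiary ester, so that 1,2-acyl migration has no opening.

Step 9
Reactants: 14 (2R,4Z)-4-bromo-2-methyl-1,3-dioxo-5-{[(2R)-pent-4-yn-2-yl]oxy}pent-4-en-2-yl octadecanoate
Product: 17 (3R,7R)-3,7-dimethyl-6,8-dioxo-3,4,7,8-tetrahydro-6H-isochromen-7-yl octadecanoate, via dienylpalladium bromide 15 (not isolated), via palladium alkoxide 16 (not isolated)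
Conditions: Pd(OAc)2 (10 mol %), PPh3 (20 mol %), NaOAc (2 equiv), n-Bu4NCl (1 equiv), DMF (0.005 M, slow addition of 14), 80 °C
Reagents that add atoms: none
Why: Proposed new method: zerovalent palladium (formed from Pd(OAc)2 and PPh3) inserts into the C8a–Br bond of the α-bromo vinylogous ester, the alkenylpalladium bromide adds syn across the tethered terminal alkyne (C8a to C4a, palladium to C5) to give dienylpalladium 15, whose C5–Pd bond, held cis to C8a, adds to the C6 aldehyde to give alkoxide 16, and β-hydride elimination of the C6–H releases the C6 ketone and HPdBr, which NaOAc returns to zerovalent palladium. The closest known reaction types are the Larock indenone annulation (aryl halide, alkyne and ortho aldehyde giving an enone) and the intramolecular palladium-catalysed acylation of aryl and alkenyl halides with aldehydes, whereas the union of a 6-exo-dig carbopalladation with a six-membered acylative termination on a fully tethered alkenyl bromide has not been shown. Ring A closes by 6-exo-dig carbopalladation and ring B by 6-exo-trig addition of the alkenylpalladium to the aldehyde carbonyl. No lasting stereocentre is created (C6 is a transient carbinol centre in 16), and C3 and C7 are untouched because C7 is quaternary and non-enolisable and C3 is a remote ether carbon. The step needs exo over endo insertion, which the C1–O2–C3–C4 tether and the (Z)-bromide (O2 cis to palladium) secure, and attack on the aldehyde and not on the C8 ketone or the ester, which ring size (six against four or seven) and the higher electrophilicity of the aldehyde secure. High dilution and the absence of copper and amine should suppress intermolecular alkyne coupling, and the mild acetate base should spare the deformylation-prone β-keto aldehyde.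

**Compound list**

1 | (S)-lactic acid | C[C@H](O)C(=O)O | starting material
2 | pivalaldehyde | CC(C)(C)C=O | starting material
3 | (2S,5S)-2-tert-butyl-5-methyl-1,3-dioxolan-4-one | C[C@H]1C(=O)O[C@@H](C(C)(C)C)O1 | intermediate
4 | lithium (2S)-2-tert-butyl-5-methyl-1,3-dioxol-4-olate (lithium enolate of 3) | [Li+].CC1=C([O-])O[C@@H](C(C)(C)C)O1 | intermediate
5 | lithium [(2S,4R)-2-tert-butyl-4-methyl-5-oxo-1,3-dioxolan-4-yl]methanolate | [Li+].[O-]C[C@]1(C)C(=O)O[C@@H](C(C)(C)C)O1 | intermediate
6 | (2S,5R)-2-tert-butyl-5-methyl-5-{[(triethylsilyl)oxy]methyl}-1,3-dioxolan-4-one | CC[Si](CC)(CC)OC[C@]1(C)C(=O)O[C@@H](C(C)(C)C)O1 | intermediate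
7 | (2R)-2-hydroxy-N-methoxy-N,2-dimethyl-3-[(triethylsilyl)oxy]propanamide | CC[Si](CC)(CC)OC[C@@](C)(O)C(=O)N(C)OC | intermediate
8 | octadecanoyl chloride (stearoyl chloride) | CCCCCCCCCCCCCCCCCC(=O)Cl | starting material
9 | (2R)-1-[methoxy(methyl)amino]-2-methyl-1-oxo-3-[(triethylsilyl)oxy]propan-2-yl octadecanoate | CC[Si](CC)(CC)OC[C@@](C)(OC(=O)CCCCCCCCCCCCCCCCC)C(=O)N(C)OC | intermediate
10 | (2R)-2-methyl-3-oxo-1-[(triethylsilyl)oxy]pent-4-yn-2-yl octadecanoate | CC[Si](CC)(CC)OC[C@@](C)(OC(=O)CCCCCCCCCCCCCCCCC)C(=O)C#C | intermediate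
11 | (R)-pent-4-yn-2-ol | C#CC[C@@H](C)O | starting material
12 | (2R,4E)-2-methyl-3-oxo-5-{[(2R)-pent-4-yn-2-yl]oxy}-1-[(triethylsilyl)oxy]pent-4-en-2-yl octadecanoate | CC[Si](CC)(CC)OC[C@@](C)(OC(=O)CCCCCCCCCCCCCCCCC)C(=O)/C=C/O[C@H](C)CC#C | intermediate
13 | (2R,4Z)-4-bromo-2-methyl-3-oxo-5-{[(2R)-pent-4-yn-2-yl]oxy}-1-[(triethylsilyl)oxy]pent-4-en-2-yl octadecanoate | CC[Si](CC)(CC)OC[C@@](C)(OC(=O)CCCCCCCCCCCCCCCCC)C(=O)/C(Br)=C/O[C@H](C)CC#C | intermediate
14 | (2R,4Z)-4-bromo-2-methyl-1,3-dioxo-5-{[(2R)-pent-4-yn-2-yl]oxy}pent-4-en-2-yl octadecanoate | O=C[C@@](C)(OC(=O)CCCCCCCCCCCCCCCCC)C(=O)/C(Br)=C/O[C@H](C)CC#C | intermediate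
15 | dienylpalladium bromide: (2R)-2-methyl-2-(octadecanoyloxy)-3-oxopropanoyl group on C8a of the (3R)-3-methyl-3,4-dihydropyran ring, exocyclic (Z)-CH–PdBr on C4a with palladium cis to C8a (ligands omitted) | Br[Pd]/C=C1/C[C@@H](C)OC=C1C(=O)[C@](C)(OC(=O)CCCCCCCCCCCCCCCCC)C=O | intermediate
16 | palladium alkoxide: bicyclic C6 carbinol of the target skeleton bound through oxygen to PdBr (C6 configuration not defined, ligands omitted) | CCCCCCCCCCCCCCCCCC(=O)O[C@]1(C)C(O[Pd]Br)C=C2C[C@@H](C)OC=C2C1=O | intermediate
17 | (3R,7R)-3,7-dimethyl-6,8-dioxo-3,4,7,8-tetrahydro-6H-isochromen-7-yl octadecanoate | CCCCCCCCCCCCCCCCCC(=O)O[C@]1(C)C(=O)C=C2C[C@@H](C)OC=C2C1=O | target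

**Totals**

Total step count: 9. Longest linear sequence: 9 steps, from (S)-lactic acid 1 to target 17.

**Steps most likely to fail**

Step 9 (the proposed new method). The alkenylpalladium formed after carbopalladation may be protonated before it adds to the hindered neopentyl-type aldehyde, the terminal alkyne may couple intermolecularly, or the β-keto aldehyde may be deformylated under the basic conditions. The fallback sets out from 14 and uses a tin-hydride radical cascade followed by an oxidation. Slow addition of Bu3SnH with AIBN in benzene at 80 °C should abstract bromine from C8a. The resulting alkenyl radical should close 6-exo-dig on the alkyne, and the new alkenyl radical at C5 should add 6-exo to the aldehyde. Hydrogen transfer to the alkoxyl radical should then give (3R,7R)-6-hydroxy-3,7-dimethyl-8-oxo-3,4,7,8-tetrahydro-6H-isochromen-7-yl octadecanoate F1, of which both C6 epimers serve. Oxidation of the allylic alcohol with Dess–Martin periodinane and NaHCO3 in CH2Cl2 comes back to the route at 17.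

Step 8. Desilylative activation of the hindered, electron-poor neopentyl silyl ether may be slow, the chlorosulfonium salt may attack the enol ether, or the β-keto aldehyde may lose its formyl group during the amine stage. The fallback sets out from 13 and unmasks the aldehyde in two stages. HF·pyridine buffered with pyridine in THF at 0 °C should give (2R,4Z)-4-bromo-1-hydroxy-2-methyl-3-oxo-5-{[(2R)-pent-4-yn-2-yl]oxy}pent-4-en-2-yl octadecanoate F2 under acidic conditions that disfavour acyl migration. Immediate oxidation with Dess–Martin periodinane and NaHCO3 in CH2Cl2 at 0 °C comes back to the route at 14.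

Step 2. Formaldehyde may oligomerise on the aldolate (hemiformal formation), the aldolate may revert on warming, or silylation may stay incomplete. The fallback sets out from 3 and replaces the aldol by an alkylation. The lithium enolate (LiN(i-Pr)2, THF, −78 °C) is alkylated with benzyl chloromethyl ether, again anti to the tert-butyl group, to give (2S,5R)-5-[(benzyloxy)methyl]-2-tert-butyl-5-methyl-1,3-dioxolan-4-one F3. Hydrogenolysis (H2, 10% Pd/C, EtOAc) should give (2S,5R)-2-tert-butyl-5-(hydroxymethyl)-5-methyl-1,3-dioxolan-4-one F4. Silylation with Et3SiCl and imidazole in DMF comes back to the route at 6.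

**Further compounds**

F1 | step 9 | (3R,7R)-6-hydroxy-3,7-dimethyl-8-oxo-3,4,7,8-tetrahydro-6H-isochromen-7-yl octadecanoate (both C6 epimers) | CCCCCCCCCCCCCCCCCC(=O)O[C@]1(C)C(O)C=C2C[C@@H](C)OC=C2C1=O
F2 | step 8 | (2R,4Z)-4-bromo-1-hydroxy-2-methyl-3-oxo-5-{[(2R)-pent-4-yn-2-yl]oxy}pent-4-en-2-yl octadecanoate | OC[C@@](C)(OC(=O)CCCCCCCCCCCCCCCCC)C(=O)/C(Br)=C/O[C@H](C)CC#C
F3 | step 2 | (2S,5R)-5-[(benzyloxy)methyl]-2-tert-butyl-5-methyl-1,3-dioxolan-4-one | c1ccccc1COC[C@]2(C)C(=O)O[C@@H](C(C)(C)C)O2
F4 | step 2 | (2S,5R)-2-tert-butyl-5-(hydroxymethyl)-5-methyl-1,3-dioxolan-4-one | OC[C@]1(C)C(=O)O[C@@H](C(C)(C)C)O1
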